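## Structural features

The target is a 2H-chromene. Ring A is a benzene ring fused through C4a and C8a to a pyran ring that holds the C3=C4 double bond and, on C2, a methyl group and a 4-hydroxy-4-methylpentyl chain. Ring A is a hydroquinone with para hydroxyls on C5 and C8, an (E)-4-hydroxycinnamoyl group on C6 and hydrogen on C7, so every carbon of ring A is differentiated. C2 is the only stereocentre: a fully substituted carbon bound to O1, of (S) configuration, with no stereogenic neighbour. It can be lost only if the O1–C2 bond breaks, as when a 2H-chromene opens to its ortho-quinone methide under heat, light or strong acid. The fragile groups are the hydroquinone (air oxidation), the 2'-hydroxychalcone (base-induced closure of the C5 hydroxyl onto the enone, conjugate addition), the styrene-like C3=C4 bond and the tertiary alcohol (both ionise in strong acid). The difficulty is to place four different substituents around ring A in the right order, to secure a tetrasubstituted carbinol ether carbon in one configuration, and to finish under very mild conditions. The key step uses the fact that C4a, C5, C6, C7, C8 and C8a, with oxygen on C5 and C8, an acyl carbon on C6 and hydrogen on C7, are exactly the six carbons that a cyclic alkenyl(methoxy)carbene of chromium, a terminal alkyne and one carbonyl ligand assemble. Ring A can therefore be grown onto a pyran ring that already holds C2.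

## Logic of the disconnections

29 is taken back through 28 to 27. The bonds cut are the three aryl O–Si bonds, then the two C–O bonds of the dioxolane and the alkyl O–Si bond. The reason is that hydroquinone, ring B phenol and enone stay masked until the last operation, so no earlier intermediate is an air-sensitive hydroquinone chalcone. The demand on the forward step is that buffered fluoride and then dilute acid suffice, in that order, so that the enone appears only when no phenoxide is left.

27 is related to 26 by the C3=C4 double bond. The cut adds two hydrogens, because the benzannulation needs a saturated pyran ring that is inert at C2. The gain is a simple chroman. The forward dehydrogenation must take hydride from C4 only, which needs O1 and the C5 oxygen as donors, silyl ethers that a quinone oxidant leaves alone, and the full substitution of C2 to stop over-oxidation.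

26 goes back to 25 by two aryl O–Si bonds, and 25 through 24 to 23 by exchange of the C8 hydroxyl for a methoxy group. The benzannulation necessarily gives C8 as a methyl ether and C5 as a free phenol. The methyl group is removed oxidatively straight away, while the molecule has neither chromene nor enone, instead of methylating C5 and oxidising a dimethoxyarene late. The demand is an oxidant that is mild and buffered enough to spare the dioxolane, and silylation under basic conditions.

23 is cut at C7–C8, C5–C6 and C4a–C5 into 12, 21 and one carbonyl ligand. This is the largest simplification: ring A with all four substituents comes from two fragments of similar size. The forward step needs one regiochemistry of alkyne insertion, and a masked enone, because an ynone would be a poor partner.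

12 is cut at the C8–C8a bond and at the O–CH3 bond into 8, 9 and a methylating agent, by way of 10 and 11. 8 goes back to 7 by one O–Si bond. The demand is lithiation only at the oxygen-bearing vinylic carbon, and a capped distal hydroxyl, since tBuLi and the oxonium salt would both attack a free one.

7 is cut at the O1–C8a bond to 6. The enol ether then comes from a terminal alkyne and the tertiary hydroxyl that is to become O1. The demand is endo (anti-Markovnikov) addition. The second hydroxyl of 6 is too remote to cyclise, so the two tertiary alcohols are told apart by ring size and not by selective protection.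

6 is cut at the C4a≡C8a triple bond to 5, and 5 through 4 at the C4–C4a bond to 3. These two one-carbon extensions turn the vinyl group into the butynyl arm without ever putting a leaving group near the tertiary carbinol, so oxetane formation and elimination cannot intervene. The demands are linear hydroformylation and a homologation that works on a lactol.

3 goes back through 2 to 1 by removing the elements of water from the distal double bond. 1 supplies the future C2 with its methyl group, oxygen, chain and a two-carbon handle. The vinyl group becomes C3 and C4 and keeps its rank over the chain, so (S) in 1 is (S) at C2 of 29. The demand is reaction at the trisubstituted alkene only, without cyclisation of the tertiary hydroxyl.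

21 goes back to 20 by a C–Si bond and to 19 by the two C–O bonds of the ketal. The terminal alkyne is needed for regiocontrol and the ketal for an electron-rich alkyne. The demand is ketalisation of an ynone without conjugate addition, and an aryl silyl ether that survives the removal of the alkynyl silyl group, which is why ring B carries a triisopropylsilyl group.

19 is cut between the carbonyl carbon and the alkyne into 16 and 17 (through 18). 16 is cut at its Cα=Cβ bond into 14 and 15, and 14 goes back to 13. The demands are single addition to the amide and (E)-selective olefination.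

## Other disconnections considered

Alternative 1: The cut takes the carbonyl carbon out from between C6 and the α-carbon of the enone (C6–C(=O) and C(=O)–Cα). Forward, zerovalent palladium inserts into the C6–I bond of iodochromene A2, the aryl–palladium bond takes up one carbonyl group from the gas phase, the (E)-styrylboronic acid A3 transmetallates, and reductive elimination gives enone A1, the tris(methoxymethyl) ether of 29.
- In its favour: the enone arrives in one late, convergent step with its E geometry carried in from A3, and A1 is one deprotection from the target. Ring A keeps a bought hydroquinone pattern, and electrophilic iodination should choose C6, which is para to O1 and ortho to the C5 oxygen.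
- Against it here: the step does nothing for the pyran ring, its double bond or C2, all of which must already be in A2. Direct coupling without carbonyl uptake competes, and A3 is prone to protodeboronation. The last step must remove three methoxymethyl groups, and the one on ring B needs acid strong enough to endanger the tertiary alcohol, the chromene and the chalcone.
- Comparison: on structure, the chosen plan forms ring A with every substituent placed, whereas this step forms only the enone. On mechanism, both rely on migratory insertion of a carbonyl ligand, with regiocontrol by sterics at chromium in one case and by an earlier halogenation in the other. On step economy for the enone itself Alternative 1 is the better, since no masked ynone has to be made and carried. On overall length it is at best the equal once the synthesis of A2 is counted.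

Alternative 2: The cut is the C4–C4a bond, which opens the pyran ring to the aryl propargyl ether A5. Forward, a cationic complex of monovalent gold activates the terminal alkyne of A5, C4a (the only free position ortho to the ether oxygen) attacks the terminal carbon in a 6-endo-dig hydroarylation, and protodeauration gives chromene ester A4.
- In its favour: the O1–C2 bond is never broken, so the configuration of the propargylic carbon passes into C2. The thermal rearrangement of such ethers, by contrast, passes through an achiral dienone. The chromene is formed at the right oxidation level, and the regiochemistry is fixed by the substitution of the arene.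
- Against it here: A5 is the difficulty. Copper-catalysed etherification of phenols with tertiary propargylic carbonates goes through a planar cationic intermediate and would erase the stereocentre. Displacement of an aryl fluoride by a tertiary alkoxide on a ring with two alkoxy donors is slow. The tertiary propargylic ether can also ionise at the Lewis-acidic gold centre. The ester of A4 still needs several steps to become the cinnamoyl ketone.
- Comparison: on structure, Alternative 2 builds the pyran ring onto a bought arene, whereas the chosen plan builds the arene onto the pyran. On mechanism, it is an electrophilic aromatic substitution at a C4a activated by two ortho oxygens and only meta to the ester, which is sound. Alternative 2 is the better in needing no dehydrogenation step, and the equal in its source of chirality, since its propargylic alcohol could come from 1. It is the weaker in stereochemical safety, because its stereocentre sits next to the reacting centres in both etherification and cyclisation, whereas C2 is a bystander in 12.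

Alternative 3: The cut is the C3=C4 double bond, which opens the pyran ring to diene A7, a tertiary aryl ether with one vinyl group on C2 and one on C4a. Forward, a ruthenium alkylidene (for example the second-generation Grubbs catalyst) joins the two vinyl groups by ring-closing metathesis, with loss of a volatile two-carbon alkene, to give acetyl chromene A6.
- In its favour: the C2 unit of A7 is the carbon skeleton of 3 with its vinyl group untouched, so the chiral pool fits without homologation, and a catalytic asymmetric allylic etherification is also conceivable. Metathesis is neutral and tolerates the tertiary alcohol and the ketone. The chromene forms directly, and the acetyl group of A6 needs one Claisen–Schmidt condensation to become the chalcone.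
- Against it here: everything rests on making A7, that is, on arylating a tertiary allylic oxygen with a 2,6-disubstituted, electron-rich arene without loss of configuration or allylic transposition. The ortho-vinyl group must be installed, and three methoxymethyl ethers again leave only with acid at the end.
- Comparison: on structure, ring A is bought with its oxygens, so no redox adjustment is needed, which is better than the chosen plan. On mechanism, closing a six-membered ring with a cis-disubstituted alkene by metathesis is at least as dependable as the benzannulation, with the risk moved into the preceding C–O bond formation. On step economy Alternative 3 is probably the shorter. The chosen plan is the safer in leaving C2 untouched from the first step to the last.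

Key step: step 13

Assumption: (S)-(+)-linalool 1 of high enantiomeric purity is taken as a commercial starting material; chromene numbering (O1, C2 … C8a) is used for all bicyclic compounds and for the atoms that become them.

Step 1
Reactants: 1 (S)-linalool, (3S)-3,7-dimethylocta-1,6-dien-3-ol
Product: 2 (3S)-5-(3,3-dimethyloxiran-2-yl)-3-methylpent-1-en-3-ol (both oxirane epimers)
Conditions: mCPBA (1.05 equiv), NaHCO3, CH2Cl2, 0 °C
Reagents that add atoms: 3-chloroperoxybenzoic acid (mCPBA), OOC(=O)c1cccc(Cl)c1
Why: Prilezhaev epoxidation; the electron-rich trisubstituted alkene reacts far faster than the vinyl group, cold buffered conditions suppress acid-catalysed attack of the C3 hydroxyl on the oxirane, the new oxirane stereocentre is unselective and is erased in step 2, and C3 is not touched.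

Step 2
Reactants: 2 (3S)-5-(3,3-dimethyloxiran-2-yl)-3-methylpent-1-en-3-ol
Product: 3 (6S)-2,6-dimethyloct-7-ene-2,6-diol
Conditions: LiEt3BH (2.5 equiv), THF, 0 °C to rt; then H2O
Reagents that add atoms: none
Why: Hydride opening of a trisubstituted epoxide at its less substituted carbon (SN2) gives the tertiary alcohol; the borohydride is much faster than attack by the internal alkoxide, and the vinyl group is inert.

Step 3
Reactants: 3 (6S)-2,6-dimethyloct-7-ene-2,6-diol
Product: 5 (5S)-5-(4-hydroxy-4-methylpentyl)-5-methyloxolan-2-ol (anomer mixture), via open-chain hydroxy aldehyde 4 (not isolated)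
Conditions: Rh(acac)(CO)2 (0.5 mol %), PPh3 (5 mol %), CO/H2 (1:1, 20 bar), toluene, 60 °C
Reagents that add atoms: carbon monoxide, [C-]#[O+]
Why: Rhodium-catalysed hydroformylation; a vinyl group on a fully substituted carbon gives only the linear aldehyde 4, which closes onto the neighbouring tertiary hydroxyl to the five-membered lactol, as is known for tertiary allylic alcohols of this type; this adds C4a without making any carbon near the carbinol electrophilic.

Step 4
Reactants: 5 (5S)-5-(4-hydroxy-4-methylpentyl)-5-methyloxolan-2-ol
Product: 6 (6S)-2,6-dimethyldec-9-yne-2,6-diol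
Conditions: dimethyl (1-diazo-2-oxopropyl)phosphonate (1.5 equiv), K2CO3 (3 equiv), MeOH, rt
Reagents that add atoms: Ohira–Bestmann reagent, dimethyl (1-diazo-2-oxopropyl)phosphonate, CC(=O)C(=[N+]=[N-])P(=O)(OC)OC
Why: Seyferth–Gilbert homologation in the Ohira–Bestmann version; the lactol reacts through its open aldehyde form with the diazomethylphosphonate anion generated in methanol, and loss of phosphate and N2 with a 1,2-hydrogen shift gives the terminal alkyne; both tertiary hydroxyls are spectators.

Step 5
Reactants: 6 (6S)-2,6-dimethyldec-9-yne-2,6-diol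
Product: 7 2-methyl-5-[(2S)-2-methyl-3,4-dihydro-2H-pyran-2-yl]pentan-2-ol
Conditions: W(CO)6 (25 mol %), DABCO (2 equiv), THF, hν (350 nm), 60 °C
Reagents that add atoms: none
Why: Tungsten-catalysed endo-cycloisomerisation of a 4-alkyn-1-ol; photogenerated W(CO)5 turns the terminal alkyne into a vinylidene, the C6 hydroxyl adds to its metal-bound carbon (6-endo, anti-Markovnikov) and protonolysis releases the cyclic enol ether; the C2 hydroxyl would have to close a ten-membered ring and stays free.

Step 6
Reactants: 7 2-methyl-5-[(2S)-2-methyl-3,4-dihydro-2H-pyran-2-yl]pentan-2-ol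
Product: 8 triethyl({2-methyl-5-[(2S)-2-methyl-3,4-dihydro-2H-pyran-2-yl]pentan-2-yl}oxy)silane
Conditions: TESOTf (1.3 equiv), 2,6-lutidine (2 equiv), CH2Cl2, −78 °C
Reagents that add atoms: triethylsilyl trifluoromethanesulfonate, CC[Si](CC)(CC)OS(=O)(=O)C(F)(F)F
Why: Silylation of a tertiary alcohol with a silyl triflate and a hindered pyridine base, which keeps the medium non-acidic so that the enol ether survives; the ether blocks the hydroxyl against tBuLi and the oxonium salt of step 7.

Step 7
Reactants: 8 triethyl({2-methyl-5-[(2S)-2-methyl-3,4-dihydro-2H-pyran-2-yl]pentan-2-yl}oxy)silane; 9 chromium hexacarbonyl, Cr(CO)6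
Product: 12 pentacarbonyl[methoxy{(6S)-6-methyl-6-[4-methyl-4-(triethylsilyloxy)pentyl]-5,6-dihydro-4H-pyran-2-yl}methylidene]chromium, via 6-lithio dihydropyran 10 (not isolated), via lithium acylchromate 11 (not isolated)
Conditions: tBuLi (1.2 equiv), THF, −78 to 0 °C; Cr(CO)6, THF, 0 °C to rt; Me3OBF4, CH2Cl2, 0 °C
Reagents that add atoms: trimethyloxonium tetrafluoroborate, C[O+](C)C.F[B-](F)(F)F
Why: Fischer carbene synthesis; tBuLi removes the vinylic hydrogen on the oxygen-bearing carbon of the cyclic enol ether, 10 adds to a carbonyl ligand of 9 to give 11, and the hard oxonium salt methylates its oxygen; C2 is a saturated carbon and is not involved.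

Step 8
Reactants: 13 4-hydroxybenzaldehyde
Product: 14 4-(triisopropylsilyloxy)benzaldehyde
Conditions: TIPSCl (1.1 equiv), imidazole (2 equiv), DMF, rt
Reagents that add atoms: chlorotriisopropylsilane, CC(C)[Si](Cl)(C(C)C)C(C)C
Why: Standard silylation of a phenol; the triisopropylsilyl group is chosen because it survives NaH, alkynyllithium, K2CO3 in methanol and DDQ, and leaves with fluoride at the end.

Step 9
Reactants: 14 4-(triisopropylsilyloxy)benzaldehyde; 15 diethyl {2-[methoxy(methyl)amino]-2-oxoethyl}phosphonate
Product: 16 (E)-N-methoxy-N-methyl-3-[4-(triisopropylsilyloxy)phenyl]prop-2-enamide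
Conditions: NaH (1.1 equiv), THF, 0 °C to rt
Reagents that add atoms: none
Why: Horner–Wadsworth–Emmons olefination with an amide-stabilised phosphonate anion, which gives the (E)-alkene.

Step 10
Reactants: 16 (E)-N-methoxy-N-methyl-3-[4-(triisopropylsilyloxy)phenyl]prop-2-enamide; 17 ethynyltrimethylsilane
Product: 19 (E)-1-[4-(triisopropylsilyloxy)phenyl]-5-(trimethylsilyl)pent-1-en-4-yn-3-one, via lithium (trimethylsilyl)acetylide 18 (not isolated)
Conditions: nBuLi (1.4 equiv), THF, −78 °C; then 16, −78 to 0 °C; sat. aq. NH4Cl, −78 °C
Reagents that add atoms: none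
Why: Weinreb ketone synthesis; 18 adds once, in a 1,2 sense, to the N-methoxy-N-methylamide and the ketone appears only on work-up; the cold, mildly acidic quench keeps the liberated hydroxylamine protonated so that it does not add to the ynone.

Step 11
Reactants: 19 (E)-1-[4-(triisopropylsilyloxy)phenyl]-5-(trimethylsilyl)pent-1-en-4-yn-3-one
Product: 20 triisopropyl(4-{(E)-2-[2-((trimethylsilyl)ethynyl)-1,3-dioxolan-2-yl]ethenyl}phenoxy)silane
Conditions: TMSOCH2CH2OTMS (2 equiv), TMSOTf (5 mol %), CH2Cl2, −78 to −20 °C; pyridine quench
Reagents that add atoms: 1,2-bis(trimethylsilyloxy)ethane, C[Si](C)(C)OCCO[Si](C)(C)C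
Why: Aprotic silyl-transfer ketalisation; TMSOTf activates the carbonyl, the bis-silyl glycol ether delivers both oxygens and hexamethyldisiloxane is the stable by-product; with no free glycol or Brønsted acid and with silicon on the alkyne terminus, conjugate addition to the ynone does not compete and the (E)-alkene is kept.

Step 12
Reactants: 20 triisopropyl(4-{(E)-2-[2-((trimethylsilyl)ethynyl)-1,3-dioxolan-2-yl]ethenyl}phenoxy)silane
Product: 21 {4-[(E)-2-(2-ethynyl-1,3-dioxolan-2-yl)ethenyl]phenoxy}triisopropylsilane
Conditions: K2CO3 (0.2 equiv), MeOH, rt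
Reagents that add atoms: none
Why: Base-catalysed methanolysis of the alkynyl C–Si bond; the aryl triisopropylsilyl ether and the dioxolane are stable to catalytic carbonate at room temperature.

Step 13
Reactants: 12 pentacarbonyl[methoxy{(6S)-6-methyl-6-[4-methyl-4-(triethylsilyloxy)pentyl]-5,6-dihydro-4H-pyran-2-yl}methylidene]chromium; 21 {4-[(E)-2-(2-ethynyl-1,3-dioxolan-2-yl)ethenyl]phenoxy}triisopropylsilane
Product: 23 (2S)-8-methoxy-2-methyl-2-[4-methyl-4-(triethylsilyloxy)pentyl]-6-{2-[(E)-2-(4-triisopropylsilyloxyphenyl)ethenyl]-1,3-dioxolan-2-yl}chroman-5-ol, via tricarbonylchromium arene complex 22 (not isolated)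
Conditions: 21 (1.5 equiv), THF (0.05 M), 55 °C, argon; then air, daylight, Et2O, rt
Reagents that add atoms: none
Why: Dötz benzannulation, the closest known case being alkenyl(alkoxy)carbene complexes of chromium carbonyl, cyclic enol ether carbenes included, with terminal alkynes. Thermal loss of one carbonyl ligand from 12 opens a site for 21, and the alkyne inserts into the chromium–carbene bond so that its terminal carbon (C7) bonds to the carbene carbon (C8) and chromium moves to C6. A second carbonyl ligand inserts to give a chromium-bound dienylketene whose ketene carbon is C5. Ring A closes by a thermal 6π-electrocyclisation between C5 and the enol ether carbon C4a, and tautomerisation of the cyclohexadienone gives the phenol, held as 22 until air and light remove the metal. No stereocentre is formed, and C2 is a remote saturated carbon that is not touched. The selectivity needed is the regiochemistry of insertion: the bulky dioxolanyl substituent takes the alkyne carbon that becomes the new carbene centre, where it avoids the carbonyl ligands that crowd the neighbouring position, so the masked acyl carbon ends on C6 beside the C5 hydroxyl and hydrogen on C7. The ketal keeps the alkyne electron-rich, since an ynone would be a poor partner, and a coordinating ether solvent at moderate temperature favours carbonyl insertion over other annulation paths.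

Step 14
Reactants: 23 (2S)-8-methoxy-2-methyl-2-[4-methyl-4-(triethylsilyloxy)pentyl]-6-{2-[(E)-2-(4-triisopropylsilyloxyphenyl)ethenyl]-1,3-dioxolan-2-yl}chroman-5-ol
Product: 25 (2S)-2-methyl-2-[4-methyl-4-(triethylsilyloxy)pentyl]-6-{2-[(E)-2-(4-triisopropylsilyloxyphenyl)ethenyl]-1,3-dioxolan-2-yl}chromane-5,8-diol, via chroman-5,8-quinone 24 (not isolated)
Conditions: PhI(OAc)2 (1.1 equiv), NaHCO3, MeCN–H2O (3:1), 0 °C; then aq. Na2S2O4, EtOAc, rt, argon
Reagents that add atoms: water, O
Why: Oxidative demethylation of a 4-methoxyphenol; ligand exchange on PhI(OAc)2 and loss of iodobenzene give a phenoxenium ion that water attacks at C8, methanol leaves to give 24, and dithionite reduces the quinone; doing this on the chroman under bicarbonate buffer, before chromene and enone exist, spares the dioxolane and the silyl ethers.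

Step 15
Reactants: 25 (2S)-2-methyl-2-[4-methyl-4-(triethylsilyloxy)pentyl]-6-{2-[(E)-2-(4-triisopropylsilyloxyphenyl)ethenyl]-1,3-dioxolan-2-yl}chromane-5,8-diol
Product: 26 (2S)-5,8-bis(tert-butyldimethylsilyloxy)-2-methyl-2-[4-methyl-4-(triethylsilyloxy)pentyl]-6-{2-[(E)-2-(4-triisopropylsilyloxyphenyl)ethenyl]-1,3-dioxolan-2-yl}chroman
Conditions: NaH (2.5 equiv), TBSCl (2.5 equiv), THF, 0 °C to rt, argon
Reagents that add atoms: tert-butylchlorodimethylsilane, CC(C)(C)[Si](C)(C)Cl
Why: Silylation of the sodium phenoxides with a silyl chloride; basic conditions are used because a silyl triflate could open the ketal, and the hindered C5 oxygen reacts readily as its anion.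

Step 16
Reactants: 26 (2S)-5,8-bis(tert-butyldimethylsilyloxy)-2-methyl-2-[4-methyl-4-(triethylsilyloxy)pentyl]-6-{2-[(E)-2-(4-triisopropylsilyloxyphenyl)ethenyl]-1,3-dioxolan-2-yl}chroman
Product: 27 (2S)-5,8-bis(tert-butyldimethylsilyloxy)-2-methyl-2-[4-methyl-4-(triethylsilyloxy)pentyl]-6-{2-[(E)-2-(4-triisopropylsilyloxyphenyl)ethenyl]-1,3-dioxolan-2-yl}-2H-chromene
Conditions: DDQ (1.5 equiv), benzene, 4 Å MS, 80 °C
Reagents that add atoms: none
Why: Dehydrogenation of a chroman to a 2H-chromene with DDQ; hydride is taken from benzylic C4, the cation being stabilised by O1 and the C5 oxygen (both ortho to C4a), and loss of a proton from C3 gives the double bond; C2 is fully substituted so no further oxidation follows, the ketal carbon has no hydrogen, and the C2 configuration is not touched.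

Step 17
Reactants: 27 (2S)-5,8-bis(tert-butyldimethylsilyloxy)-2-methyl-2-[4-methyl-4-(triethylsilyloxy)pentyl]-6-{2-[(E)-2-(4-triisopropylsilyloxyphenyl)ethenyl]-1,3-dioxolan-2-yl}-2H-chromene
Product: 29 (E)-1-[(2S)-5,8-dihydroxy-2-(4-hydroxy-4-methylpentyl)-2-methyl-2H-chromen-6-yl]-3-(4-hydroxyphenyl)prop-2-en-1-one, via desilylated triphenol ketal 28 (not isolated)
Conditions: TBAF (3.3 equiv), AcOH (3.3 equiv), THF, 0 °C, argon; then 1 M aq. HCl, THF, rt
Reagents that add atoms: water, O
Why: Buffered fluoride cleaves the three aryl silyl ethers while the enone is still masked, so no phenoxide ever meets a chalcone; dilute acid then hydrolyses the benzylic, allylic dioxolane through a strongly stabilised oxocarbenium ion and removes the tertiary triethylsilyl group, conditions that chromene, tertiary alcohol and 2'-hydroxychalcone tolerate.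

## Compound list

1 | (S)-linalool, (3S)-3,7-dimethylocta-1,6-dien-3-ol | CC(C)=CCC[C@@](O)(C)C=C | starting material
2 | (3S)-5-(3,3-dimethyloxiran-2-yl)-3-methylpent-1-en-3-ol (both oxirane epimers) | CC1(C)OC1CC[C@@](O)(C)C=C | intermediate
3 | (6S)-2,6-dimethyloct-7-ene-2,6-diol | CC(C)(O)CCC[C@@](O)(C)C=C | intermediate
4 | (4S)-4,8-dihydroxy-4,8-dimethylnonanal | CC(C)(O)CCC[C@@](O)(C)CCC=O | intermediate (not isolated)
5 | (5S)-5-(4-hydroxy-4-methylpentyl)-5-methyloxolan-2-ol (anomer mixture) | CC(C)(O)CCC[C@@]1(C)CCC(O)O1 | intermediate
6 | (6S)-2,6-dimethyldec-9-yne-2,6-diol | CC(C)(O)CCC[C@@](O)(C)CCC#C | intermediate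
7 | 2-methyl-5-[(2S)-2-methyl-3,4-dihydro-2H-pyran-2-yl]pentan-2-ol | CC(C)(O)CCC[C@@]1(C)CCC=CO1 | intermediate
8 | triethyl({2-methyl-5-[(2S)-2-methyl-3,4-dihydro-2H-pyran-2-yl]pentan-2-yl}oxy)silane | CC(C)(O[Si](CC)(CC)CC)CCC[C@@]1(C)CCC=CO1 | intermediate
9 | chromium hexacarbonyl, Cr(CO)6 | O=C=[Cr](=C=O)(=C=O)(=C=O)(=C=O)=C=O | starting material
10 | {(6S)-6-methyl-6-[4-methyl-4-(triethylsilyloxy)pentyl]-5,6-dihydro-4H-pyran-2-yl}lithium | CC(C)(O[Si](CC)(CC)CC)CCC[C@@]1(C)CCC=C([Li])O1 | intermediate (not isolated)
11 | lithium pentacarbonyl[{(6S)-6-methyl-6-[4-methyl-4-(triethylsilyloxy)pentyl]-5,6-dihydro-4H-pyran-2-yl}carbonyl]chromate | CC(C)(O[Si](CC)(CC)CC)CCC[C@@]1(C)CCC=C(O1)C([O-])=[Cr](=C=O)(=C=O)(=C=O)(=C=O)=C=O.[Li+] | intermediate (not isolated)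
12 | pentacarbonyl[methoxy{(6S)-6-methyl-6-[4-methyl-4-(triethylsilyloxy)pentyl]-5,6-dihydro-4H-pyran-2-yl}methylidene]chromium | CC(C)(O[Si](CC)(CC)CC)CCC[C@@]1(C)CCC=C(O1)C(OC)=[Cr](=C=O)(=C=O)(=C=O)(=C=O)=C=O | intermediate
13 | 4-hydroxybenzaldehyde | O=Cc1ccc(O)cc1 | starting material
14 | 4-(triisopropylsilyloxy)benzaldehyde | O=Cc1ccc(O[Si](C(C)C)(C(C)C)C(C)C)cc1 | intermediate
15 | diethyl {2-[methoxy(methyl)amino]-2-oxoethyl}phosphonate | CCOP(=O)(CC(=O)N(C)OC)OCC | starting material
16 | (E)-N-methoxy-N-methyl-3-[4-(triisopropylsilyloxy)phenyl]prop-2-enamide | CON(C)C(=O)/C=C/c1ccc(O[Si](C(C)C)(C(C)C)C(C)C)cc1 | intermediate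
17 | ethynyltrimethylsilane | C#C[Si](C)(C)C | starting material
18 | lithium (trimethylsilyl)acetylide | [Li]C#C[Si](C)(C)C | intermediate (not isolated)
19 | (E)-1-[4-(triisopropylsilyloxy)phenyl]-5-(trimethylsilyl)pent-1-en-4-yn-3-one | C[Si](C)(C)C#CC(=O)/C=C/c1ccc(O[Si](C(C)C)(C(C)C)C(C)C)cc1 | intermediate
20 | triisopropyl(4-{(E)-2-[2-((trimethylsilyl)ethynyl)-1,3-dioxolan-2-yl]ethenyl}phenoxy)silane | C[Si](C)(C)C#CC1(/C=C/c2ccc(O[Si](C(C)C)(C(C)C)C(C)C)cc2)OCCO1 | intermediate
21 | {4-[(E)-2-(2-ethynyl-1,3-dioxolan-2-yl)ethenyl]phenoxy}triisopropylsilane | C#CC1(/C=C/c2ccc(O[Si](C(C)C)(C(C)C)C(C)C)cc2)OCCO1 | intermediate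
22 | tricarbonylchromium complex of 23, Cr(CO)3 bound η6 to ring A (written as a dot-separated pair) | CC(C)(O[Si](CC)(CC)CC)CCC[C@@]1(C)CCc2c(O)c(C3(/C=C/c4ccc(O[Si](C(C)C)(C(C)C)C(C)C)cc4)OCCO3)cc(OC)c2O1.O=C=[Cr](=C=O)=C=O | intermediate (not isolated)
23 | (2S)-8-methoxy-2-methyl-2-[4-methyl-4-(triethylsilyloxy)pentyl]-6-{2-[(E)-2-(4-triisopropylsilyloxyphenyl)ethenyl]-1,3-dioxolan-2-yl}chroman-5-ol | CC(C)(O[Si](CC)(CC)CC)CCC[C@@]1(C)CCc2c(O)c(C3(/C=C/c4ccc(O[Si](C(C)C)(C(C)C)C(C)C)cc4)OCCO3)cc(OC)c2O1 | intermediate
24 | (2S)-2-methyl-2-[4-methyl-4-(triethylsilyloxy)pentyl]-6-{2-[(E)-2-(4-triisopropylsilyloxyphenyl)ethenyl]-1,3-dioxolan-2-yl}-3,4-dihydro-2H-chromene-5,8-dione | CC(C)(O[Si](CC)(CC)CC)CCC[C@@]1(C)CCC2=C(O1)C(=O)C=C(C3(/C=C/c4ccc(O[Si](C(C)C)(C(C)C)C(C)C)cc4)OCCO3)C2=O | intermediate (not isolated)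
25 | (2S)-2-methyl-2-[4-methyl-4-(triethylsilyloxy)pentyl]-6-{2-[(E)-2-(4-triisopropylsilyloxyphenyl)ethenyl]-1,3-dioxolan-2-yl}chromane-5,8-diol | CC(C)(O[Si](CC)(CC)CC)CCC[C@@]1(C)CCc2c(O)c(C3(/C=C/c4ccc(O[Si](C(C)C)(C(C)C)C(C)C)cc4)OCCO3)cc(O)c2O1 | intermediate
26 | (2S)-5,8-bis(tert-butyldimethylsilyloxy)-2-methyl-2-[4-methyl-4-(triethylsilyloxy)pentyl]-6-{2-[(E)-2-(4-triisopropylsilyloxyphenyl)ethenyl]-1,3-dioxolan-2-yl}chroman | CC(C)(O[Si](CC)(CC)CC)CCC[C@@]1(C)CCc2c(O[Si](C)(C)C(C)(C)C)c(C3(/C=C/c4ccc(O[Si](C(C)C)(C(C)C)C(C)C)cc4)OCCO3)cc(O[Si](C)(C)C(C)(C)C)c2O1 | intermediate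
27 | (2S)-5,8-bis(tert-butyldimethylsilyloxy)-2-methyl-2-[4-methyl-4-(triethylsilyloxy)pentyl]-6-{2-[(E)-2-(4-triisopropylsilyloxyphenyl)ethenyl]-1,3-dioxolan-2-yl}-2H-chromene | CC(C)(O[Si](CC)(CC)CC)CCC[C@@]1(C)C=Cc2c(O[Si](C)(C)C(C)(C)C)c(C3(/C=C/c4ccc(O[Si](C(C)C)(C(C)C)C(C)C)cc4)OCCO3)cc(O[Si](C)(C)C(C)(C)C)c2O1 | intermediate
28 | (2S)-6-{2-[(E)-2-(4-hydroxyphenyl)ethenyl]-1,3-dioxolan-2-yl}-2-methyl-2-[4-methyl-4-(triethylsilyloxy)pentyl]-2H-chromene-5,8-diol | CC(C)(O[Si](CC)(CC)CC)CCC[C@@]1(C)C=Cc2c(O)c(C3(/C=C/c4ccc(O)cc4)OCCO3)cc(O)c2O1 | intermediate (not isolated)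
29 | (E)-1-[(2S)-5,8-dihydroxy-2-(4-hydroxy-4-methylpentyl)-2-methyl-2H-chromen-6-yl]-3-(4-hydroxyphenyl)prop-2-en-1-one | CC(C)(O)CCC[C@@]1(C)C=Cc2c(O)c(C(=O)/C=C/c3ccc(O)cc3)cc(O)c2O1 | target

## Step count and least certain steps

Total: 17 steps (steps 1–7 for the carbene, steps 8–12 for the alkyne, steps 13–17 after their union). Longest linear sequence: 12 steps (steps 1–7 and 13–17).

Step 13 (key step). The most likely failure is slow alkyne insertion, caused by the fully substituted propargylic carbon of 21. Thermal decomposition of the carbene complex and insertion without carbonyl uptake then gain ground, and the labile ketal may ionise during demetalation. The fallback builds ring A without the C6 substituent and brings the cinnamoyl group in by aryl-lithium acylation. It sets out from 12 (and uses 16) and returns at 29.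
- Benzannulation of 12 with acetylene gas in THF at 50 °C, followed by air, gives (2S)-8-methoxy-2-methyl-2-[4-methyl-4-(triethylsilyloxy)pentyl]chroman-5-ol F1.
- NaH and chloromethyl methyl ether give its methoxymethyl ether F2.
- sBuLi and TMEDA lithiate C6, ortho to the methoxymethoxy group, and acylation with 16 gives the chroman chalcone F3.
- DDQ dehydrogenates it to the chromene chalcone F4.
- Dilute aqueous HCl in THF removes the methoxymethyl and triethylsilyl groups to give the 5-hydroxy-8-methoxy chalcone F5.
- PhI(OAc)2 and then Na2S2O4 give, through the quinone F6, the hydroquinone F7.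
- HF·pyridine removes the triisopropylsilyl group to give 29.

Step 16. Hydride abstraction from C4 may be slow next to the bulky C5 silyloxy group, and the acidic hydroquinone formed from the oxidant may start ketal loss. The fallback replaces hydride abstraction by radical substitution and elimination. From 26, NBS and AIBN in PhCF3 at 80 °C give the 4-bromochroman F8, and DBU in toluene eliminates hydrogen bromide to return 27.

Step 5. Addition of the hindered tertiary hydroxyl to the tungsten vinylidene may be sluggish, with catalyst decay or exo closure competing. The fallback builds the enol ether by carbonyl olefination and acetal chemistry. From 5, methoxymethylenetriphenylphosphorane (from the phosphonium chloride and KN(SiMe3)2, in excess) gives the enol ether (6S)-10-methoxy-2,6-dimethyldec-9-ene-2,6-diol F9. Pyridinium p-toluenesulfonate in hot toluene closes it to the 2-methoxyoxane F10 and drives off methanol to return 7.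

Step 11. Ketalisation of the cross-conjugated, donor-stabilised carbonyl may stop short, or conjugate addition to the ynone may set in. The fallback goes through the acyclic ketal, whose formation is driven by irreversible consumption of water. From 19, HC(OMe)3 in MeOH with catalytic camphorsulfonic acid gives the dimethyl ketal F11. Exchange with ethylene glycol (catalytic pyridinium p-toluenesulfonate, benzene, removal of methanol) returns 20.

Step 1. Acid-promoted cyclisation of the C3 hydroxyl onto the new oxirane may occur during reaction or isolation. The fallback avoids the epoxide altogether. From 1, Mukaiyama hydration (Co(acac)2, PhSiH3, O2, iPrOH) transfers a hydrogen atom to the trisubstituted alkene, and the tertiary radical is trapped by oxygen, to return 3 directly. The selectivity over the vinyl group would then be the point to watch.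

## Further compounds

F1 | step 13 | (2S)-8-methoxy-2-methyl-2-[4-methyl-4-(triethylsilyloxy)pentyl]chroman-5-ol | CC(C)(O[Si](CC)(CC)CC)CCC[C@@]1(C)CCc2c(O)ccc(OC)c2O1
F2 | step 13 | (2S)-8-methoxy-5-(methoxymethoxy)-2-methyl-2-[4-methyl-4-(triethylsilyloxy)pentyl]chroman | CC(C)(O[Si](CC)(CC)CC)CCC[C@@]1(C)CCc2c(OCOC)ccc(OC)c2O1
F3 | step 13 | (E)-1-{(2S)-8-methoxy-5-(methoxymethoxy)-2-methyl-2-[4-methyl-4-(triethylsilyloxy)pentyl]chroman-6-yl}-3-[4-(triisopropylsilyloxy)phenyl]prop-2-en-1-one | CC(C)(O[Si](CC)(CC)CC)CCC[C@@]1(C)CCc2c(OCOC)c(C(=O)/C=C/c3ccc(O[Si](C(C)C)(C(C)C)C(C)C)cc3)cc(OC)c2O1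
F4 | step 13 | (E)-1-{(2S)-8-methoxy-5-(methoxymethoxy)-2-methyl-2-[4-methyl-4-(triethylsilyloxy)pentyl]-2H-chromen-6-yl}-3-[4-(triisopropylsilyloxy)phenyl]prop-2-en-1-one | CC(C)(O[Si](CC)(CC)CC)CCC[C@@]1(C)C=Cc2c(OCOC)c(C(=O)/C=C/c3ccc(O[Si](C(C)C)(C(C)C)C(C)C)cc3)cc(OC)c2O1
F5 | step 13 | (E)-1-[(2S)-5-hydroxy-2-(4-hydroxy-4-methylpentyl)-8-methoxy-2-methyl-2H-chromen-6-yl]-3-[4-(triisopropylsilyloxy)phenyl]prop-2-en-1-one | CC(C)(O)CCC[C@@]1(C)C=Cc2c(O)c(C(=O)/C=C/c3ccc(O[Si](C(C)C)(C(C)C)C(C)C)cc3)cc(OC)c2O1
F6 | step 13 | (2S)-2-(4-hydroxy-4-methylpentyl)-2-methyl-6-{(E)-3-[4-(triisopropylsilyloxy)phenyl]prop-2-enoyl}-2H-chromene-5,8-dione | CC(C)(O)CCC[C@@]1(C)C=CC2=C(O1)C(=O)C=C(C(=O)/C=C/c3ccc(O[Si](C(C)C)(C(C)C)C(C)C)cc3)C2=O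
F7 | step 13 | (E)-1-[(2S)-5,8-dihydroxy-2-(4-hydroxy-4-methylpentyl)-2-methyl-2H-chromen-6-yl]-3-[4-(triisopropylsilyloxy)phenyl]prop-2-en-1-one | CC(C)(O)CCC[C@@]1(C)C=Cc2c(O)c(C(=O)/C=C/c3ccc(O[Si](C(C)C)(C(C)C)C(C)C)cc3)cc(O)c2O1
F8 | step 16 | (2S)-4-bromo-5,8-bis(tert-butyldimethylsilyloxy)-2-methyl-2-[4-methyl-4-(triethylsilyloxy)pentyl]-6-{2-[(E)-2-(4-triisopropylsilyloxyphenyl)ethenyl]-1,3-dioxolan-2-yl}chroman (both C4 epimers) | CC(C)(O[Si](CC)(CC)CC)CCC[C@@]1(C)CC(Br)c2c(O[Si](C)(C)C(C)(C)C)c(C3(/C=C/c4ccc(O[Si](C(C)C)(C(C)C)C(C)C)cc4)OCCO3)cc(O[Si](C)(C)C(C)(C)C)c2O1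
F9 | step 5 | (6S)-10-methoxy-2,6-dimethyldec-9-ene-2,6-diol (E and Z) | CC(C)(O)CCC[C@@](O)(C)CCC=COC
F10 | step 5 | 5-[(2S)-6-methoxy-2-methyloxan-2-yl]-2-methylpentan-2-ol (both acetal epimers) | CC(C)(O)CCC[C@@]1(C)CCCC(OC)O1
F11 | step 11 | {4-[(E)-3,3-dimethoxy-5-(trimethylsilyl)pent-1-en-4-yn-1-yl]phenoxy}triisopropylsilane | C[Si](C)(C)C#CC(OC)(OC)/C=C/c1ccc(O[Si](C(C)C)(C(C)C)C(C)C)cc1
F0 | step 1 | none | none
A1 | alternative 1 | (E)-1-[(2S)-2-(4-hydroxy-4-methylpentyl)-5,8-bis(methoxymethoxy)-2-methyl-2H-chromen-6-yl]-3-[4-(methoxymethoxy)phenyl]prop-2-en-1-one | CC(C)(O)CCC[C@@]1(C)C=Cc2c(OCOC)c(C(=O)/C=C/c3ccc(OCOC)cc3)cc(OCOC)c2O1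
A2 | alternative 1 | (2S)-2-(4-hydroxy-4-methylpentyl)-6-iodo-5,8-bis(methoxymethoxy)-2-methyl-2H-chromene | CC(C)(O)CCC[C@@]1(C)C=Cc2c(OCOC)c(I)cc(OCOC)c2O1
A3 | alternative 1 | (E)-2-[4-(methoxymethoxy)phenyl]ethenylboronic acid | COCOc1ccc(/C=C/B(O)O)cc1
A4 | alternative 2 | methyl (2S)-5,8-bis(methoxymethoxy)-2-methyl-2-[4-methyl-4-(triethylsilyloxy)pentyl]-2H-chromene-6-carboxylate | CC(C)(O[Si](CC)(CC)CC)CCC[C@@]1(C)C=Cc2c(OCOC)c(C(=O)OC)cc(OCOC)c2O1
A5 | alternative 2 | methyl 4-{[(3S)-3,7-dimethyl-7-(triethylsilyloxy)oct-1-yn-3-yl]oxy}-2,5-bis(methoxymethoxy)benzoate | CC(C)(O[Si](CC)(CC)CC)CCC[C@@](Oc1cc(OCOC)c(C(=O)OC)cc1OCOC)(C)C#C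
A6 | alternative 3 | (2S)-6-acetyl-2-(4-hydroxy-4-methylpentyl)-5,8-bis(methoxymethoxy)-2-methyl-2H-chromene | CC(C)(O)CCC[C@@]1(C)C=Cc2c(OCOC)c(C(C)=O)cc(OCOC)c2O1
A7 | alternative 3 | 1-{3-ethenyl-4-[((3S)-7-hydroxy-3,7-dimethyloct-1-en-3-yl)oxy]-2,5-bis(methoxymethoxy)phenyl}ethanone | CC(C)(O)CCC[C@@](Oc1c(C=C)c(OCOC)c(C(C)=O)cc1OCOC)(C)C=C
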